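**Strategy.** Everything rests on cutting ring A away from a carvone-derived ring B at C1–C10 and C4–C5. The feature exploited is the syn relationship on ring B between the C11–C15 chain on C9 and the C20 methyl on quaternary C10. C9 is therefore set first on (S)-carvone, anti to the C7 isopropenyl, and the resulting enolate is stored as its silyl enol ether (C5=C10). In one operation ethyl vinyl ketone then quaternises C10 anti to the chain and aldol condensation closes ring A, giving the C4-methyl enone (C3=O, C4=C5). The precursor is thus the trimethylsilyl enol ether of trans-9-alkyl dihydrocarvone with C15 as a silyl ether.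

Key step: step 6

Remark: locants and α/β follow labdane numbering with the C20 methyl β; the target is (5S,7R,9R,10S,13R)-7α-acetoxylabd-8(17)-en-15-oic acid, and all labdane-named compounds below have 5α-H, 9α-H (chain β), 10β-CH3 and 13R.
Remark: C13 comes out R only if the free carboxyl carbon of hemiester 1 becomes C11 and its ester carbon becomes C15; the route is built on that assignment.
Remark: in step 9 the hot KOH is assumed to cleave the primary silyl ether together with the acetate; any silyl ether that survives is compound 21 itself, so step 10 converges either way.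

**Route**

Step 1
Reactants: 1 methyl hydrogen (R)-3-methylglutarate
Product: 2 methyl (R)-5-hydroxy-3-methylpentanoate
Conditions: BH3·SMe2 (1.1 equiv), THF, −10 °C → rt; MeOH quench; used crude
Reagents that add atoms: none
Why: Chemoselective borane reduction of a carboxylic acid beside an ester (the acyloxyborane is reduced far faster than the ester), which leaves the stereocentre untouched; the crude hydroxy ester is carried on at once so that it cannot lactonise.

Step 2
Reactants: 2 methyl (R)-5-hydroxy-3-methylpentanoate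
Product: 3 methyl (S)-5-bromo-3-methylpentanoate
Conditions: CBr4, PPh3, CH2Cl2, 0 °C
Reagents that add atoms: carbon tetrabromide, BrC(Br)(Br)Br
Why: Appel bromination of a primary alcohol through its alkoxyphosphonium ion; the stereocentre is not involved and its descriptor changes to S by priority only.

Step 3
Reactants: 3 methyl (S)-5-bromo-3-methylpentanoate
Product: 4 (S)-5-bromo-3-methylpentan-1-ol
Conditions: i-Bu2AlH (2.3 equiv), CH2Cl2, −78 → 0 °C; aq. KNaC4H4O6 (potassium sodium tartrate)
Reagents that add atoms: none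
Why: Ester reduction to the primary alcohol with i-Bu2AlH, which leaves a primary alkyl bromide alone at low temperature.

Step 4
Reactants: 4 (S)-5-bromo-3-methylpentan-1-ol
Product: 5 (S)-[(5-bromo-3-methylpentyl)oxy](tert-butyl)dimethylsilane
Conditions: t-BuMe2SiCl, imidazole, CH2Cl2, 0 °C → rt
Reagents that add atoms: tert-butyldimethylsilyl chloride, CC(C)(C)[Si](C)(C)Cl
Why: Standard silylation of a primary alcohol, giving a C15 ether that tolerates the Grignard, Lewis-acid, alkoxide and dissolving-metal steps ahead.

Step 5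
Reactants: 5 (S)-[(5-bromo-3-methylpentyl)oxy](tert-butyl)dimethylsilane; 6 (S)-(+)-carvone
Product: 8 (3S,5S)-3-[(3R)-5-(tert-butyldimethylsilyloxy)-3-methylpentyl]-2-methyl-5-(prop-1-en-2-yl)-1-(trimethylsilyloxy)cyclohex-1-ene, via Grignard reagent 7 (not isolated)
Conditions: Mg, THF, 40 °C; CuBr·SMe2 (10 mol %), HMPA, then 6 + Me3SiCl, THF, −78 → −40 °C; Et3N, cold aq. NaHCO3
Reagents that add atoms: chlorotrimethylsilane, C[Si](C)(C)Cl
Why: Copper-catalysed, chlorosilane-accelerated conjugate addition of a Grignard reagent to an enone; the alkyl group should enter C9 axially, anti to the C7 isopropenyl group (chain trans to isopropenyl), and in-situ O-silylation fixes the enolate as the C5=C10 enol ether only.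

Step 6
Reactants: 8 (3S,5S)-3-[(3R)-5-(tert-butyldimethylsilyloxy)-3-methylpentyl]-2-methyl-5-(prop-1-en-2-yl)-1-(trimethylsilyloxy)cyclohex-1-ene; 9 ethyl vinyl ketone
Product: 13 (4aR,5S,7S)-5-[(3R)-5-(tert-butyldimethylsilyloxy)-3-methylpentyl]-1,4a-dimethyl-7-(prop-1-en-2-yl)-4,4a,5,6,7,8-hexahydronaphthalen-2(3H)-one, via silyl enol ether adduct 10 (not isolated), via 1,5-diketone 11 (not isolated), via ketol 12 (not isolated)
Conditions: 9 (1.3 equiv), Ph3CSbCl6 (5 mol %), CH2Cl2, −78 °C; pyridine quench, solvent switch; NaOMe, MeOH, rt → 45 °C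
Reagents that add atoms: none
Why: The trityl cation activates 9 towards the tetrasubstituted silyl enol ether, which attacks through C10 (Mukaiyama–Michael addition) and passes its silyl group to the new enolate oxygen to give 10; methoxide then frees diketone 11, whose ethyl-ketone enolate (C4) adds to the C5 carbonyl, and ketol 12 loses water (aldol condensation), the whole being a Robinson annulation. The closest known reaction type is the Lewis-acid Michael addition of carvone-derived silyl enol ethers to vinyl ketones followed by base cyclisation. Ring A is closed in the 6-(enolendo)-exo-trig mode. The only new stereocentre, C10, is controlled by the C9 chain: allylic strain with the C10 methyl holds that chain pseudoaxial (the trans C7 isopropenyl stays equatorial), so the acceptor adds axially on the opposite face and the C20 methyl ends up syn to the chain. The step needs face selectivity at C10 and reaction at C10 only; the neighbouring C9 substituent secures the first and the fixed C5=C10 position of the enol ether, set in step 5, secures the second. The alternative aldol (C6 onto C3) is reversible and cannot dehydrate, so the conjugated enone 13 should be the thermodynamic sink.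

Step 7
Reactants: 13 (4aR,5S,7S)-5-[(3R)-5-(tert-butyldimethylsilyloxy)-3-methylpentyl]-1,4a-dimethyl-7-(prop-1-en-2-yl)-4,4a,5,6,7,8-hexahydronaphthalen-2(3H)-one
Product: 15 15-(tert-butyldimethylsilyloxy)-7α-(prop-1-en-2-yl)-17-norlabdan-3-one, via lithium enolate 14 (not isolated)
Conditions: Li (2.2 equiv), NH3(l)/THF, t-BuOH (1.0 equiv), −78 → −33 °C; isoprene; MeI (excess), −78 °C → rt
Reagents that add atoms: iodomethane, CI
Why: Dissolving-metal reduction of the enone with regiospecific alkylation of the resulting C3=C4 enolate (reductive alkylation); axial protonation of C5 anti to the C20 methyl should set the trans ring fusion (5α-H) and methylation at C4 completes the gem-dimethyl group, while the isolated isopropenyl group and the silyl ether are inert.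

Step 8
Reactants: 15 15-(tert-butyldimethylsilyloxy)-7α-(prop-1-en-2-yl)-17-norlabdan-3-one
Product: 18 7α-acetoxy-15-(tert-butyldimethylsilyloxy)-17-norlabdan-3-one, via methoxy hydroperoxide 16 (not isolated), via peracetate 17 (not isolated)
Conditions: O3, CH2Cl2/MeOH, NaHCO3, −78 °C; N2 purge, concentrate; Ac2O, Et3N, 4-(dimethylamino)pyridine (cat.), CH2Cl2, 0 → 40 °C
Reagents that add atoms: ozone, [O-][O+]=O; methanol, CO
Why: Ozonolysis in methanol traps the carbonyl oxide as the α-methoxy hydroperoxide, whose peracetate undergoes Criegee rearrangement with migration of the secondary C7 carbon to oxygen with retention; no peracid is present, so the C3 ketone is not oxidised.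

Step 9
Reactants: 18 7α-acetoxy-15-(tert-butyldimethylsilyloxy)-17-norlabdan-3-one
Product: 20 17-norlabdane-7α,15-diol, via hydrazone 19 (not isolated)
Conditions: N2H4·H2O (excess), KOH, diethylene glycol, 130 °C; distil to 200 °C
Reagents that add atoms: none
Why: Wolff–Kishner reduction (Huang–Minlon procedure) removes the hindered C3 carbonyl through its hydrazone with loss of N2, and the same hot KOH saponifies the C7 acetate and cleaves the primary silyl ether; C4 is quaternary and C2 is a methylene, so no stereocentre can epimerise.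

Step 10
Reactants: 20 17-norlabdane-7α,15-diol
Product: 21 15-(tert-butyldimethylsilyloxy)-17-norlabdan-7α-ol
Conditions: t-BuMe2SiCl (1.1 equiv), imidazole, CH2Cl2, 0 °C
Reagents that add atoms: tert-butyldimethylsilyl chloride, CC(C)(C)[Si](C)(C)Cl
Why: Selective silylation of the primary C15 hydroxyl over the hindered axial secondary C7 hydroxyl.

Step 11
Reactants: 21 15-(tert-butyldimethylsilyloxy)-17-norlabdan-7α-ol
Product: 22 15-(tert-butyldimethylsilyloxy)-17-norlabdan-7-one
Conditions: Dess–Martin periodinane, NaHCO3, CH2Cl2, rt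
Reagents that add atoms: none
Why: Dess–Martin oxidation of a secondary alcohol to the ketone under buffered conditions that spare the silyl ether; C5 and C9 are β to the new carbonyl and cannot epimerise.

Step 12
Reactants: 22 15-(tert-butyldimethylsilyloxy)-17-norlabdan-7-one
Product: 23 15-(tert-butyldimethylsilyloxy)-8-(hydroxymethylene)-17-norlabdan-7-one
Conditions: NaH, HCO2Et, THF, EtOH (cat.), 0 °C → rt; cold dilute HCl work-up
Reagents that add atoms: ethyl formate, CCOC=O
Why: Reversible Claisen formylation under thermodynamic control, expected at C8 rather than C6 because C6 is flanked by C5 and the C4 gem-dimethyl group, as 3-keto-5α-decalin systems formylate on the side remote from the ring fusion.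

Step 13
Reactants: 23 15-(tert-butyldimethylsilyloxy)-8-(hydroxymethylene)-17-norlabdan-7-one
Product: 24 15-(tert-butyldimethylsilyloxy)labd-8(17)-en-7-one
Conditions: 37 % aq. HCHO, K2CO3, THF, rt; used without delay
Reagents that add atoms: formaldehyde, C=O
Why: Deformylative methylenation: the β-keto aldehyde enolate adds to formaldehyde at C8, the formyl group moves to the new hydroxyl and formate is lost by E1cB elimination, which places the exocyclic C8=C17 bond regiospecifically.

Step 14
Reactants: 24 15-(tert-butyldimethylsilyloxy)labd-8(17)-en-7-one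
Product: 25 15-(tert-butyldimethylsilyloxy)labd-8(17)-en-7β-ol
Conditions: NaBH4, CeCl3·7H2O, MeOH, −78 → −20 °C
Reagents that add atoms: none
Why: Luche 1,2-reduction of the enone; hydride should arrive axially on the α face, past only the axial H5 and H9, to give the equatorial 7β-alcohol.

Step 15
Reactants: 25 15-(tert-butyldimethylsilyloxy)labd-8(17)-en-7β-ol
Product: 26 7α-acetoxy-15-(tert-butyldimethylsilyloxy)labd-8(17)-ene
Conditions: AcOH, PPh3, diisopropyl azodicarboxylate, THF, 0 °C → rt
Reagents that add atoms: acetic acid, CC(=O)O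
Why: Mitsunobu esterification; acetate displaces the oxyphosphonium group at C7 with inversion along the axial α trajectory, setting the 7α (7R) acetate.

Step 16
Reactants: 26 7α-acetoxy-15-(tert-butyldimethylsilyloxy)labd-8(17)-ene
Product: 27 7α-acetoxylabd-8(17)-en-15-ol
Conditions: HF·pyridine, pyridine, THF, 0 °C → rt
Reagents that add atoms: none
Why: Fluoride cleavage of the primary silyl ether under buffered conditions that leave the allylic acetate and the exocyclic alkene alone.

Step 17
Reactants: 27 7α-acetoxylabd-8(17)-en-15-ol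
Product: 28 7α-acetoxylabd-8(17)-en-15-oic acid
Conditions: 2,2,6,6-tetramethylpiperidin-1-oxyl (cat.), PhI(OAc)2 (2.2 equiv), MeCN/H2O (1:1), rt
Reagents that add atoms: water, O
Why: Oxoammonium-mediated oxidation of the primary alcohol through the aldehyde hydrate to the acid, a method that tolerates the alkene and the acetate and touches no stereocentre.

**Compound list**

1 | methyl hydrogen (R)-3-methylglutarate | OC(=O)C[C@@H](C)CC(=O)OC | starting material
2 | methyl (R)-5-hydroxy-3-methylpentanoate | OCC[C@@H](C)CC(=O)OC | intermediate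
3 | methyl (S)-5-bromo-3-methylpentanoate | BrCC[C@@H](C)CC(=O)OC | intermediate
4 | (S)-5-bromo-3-methylpentan-1-ol | BrCC[C@@H](C)CCO | intermediate
5 | (S)-[(5-bromo-3-methylpentyl)oxy](tert-butyl)dimethylsilane | BrCC[C@@H](C)CCO[Si](C)(C)C(C)(C)C | intermediate
6 | (S)-(+)-carvone | CC(=C)[C@H]1CC=C(C)C(=O)C1 | starting material
7 | (S)-[5-(tert-butyldimethylsilyloxy)-3-methylpentyl]magnesium bromide | Br[Mg]CC[C@@H](C)CCO[Si](C)(C)C(C)(C)C | intermediate (not isolated)
8 | (3S,5S)-3-[(3R)-5-(tert-butyldimethylsilyloxy)-3-methylpentyl]-2-methyl-5-(prop-1-en-2-yl)-1-(trimethylsilyloxy)cyclohex-1-ene (key-step precursor; chain trans to isopropenyl) | CC(=C)[C@H]1C[C@H](CC[C@@H](C)CCO[Si](C)(C)C(C)(C)C)C(C)=C(O[Si](C)(C)C)C1 | intermediate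
9 | ethyl vinyl ketone (pent-1-en-3-one) | C=CC(=O)CC | starting material
10 | (2R,3S,5S)-3-[(3R)-5-(tert-butyldimethylsilyloxy)-3-methylpentyl]-2-methyl-5-(prop-1-en-2-yl)-2-[3-(trimethylsilyloxy)pent-2-en-1-yl]cyclohexan-1-one (E/Z mixture) | O=C1C[C@@H](C(C)=C)C[C@H](CC[C@@H](C)CCO[Si](C)(C)C(C)(C)C)[C@@]1(C)CC=C(CC)O[Si](C)(C)C | intermediate (not isolated)
11 | (2R,3S,5S)-3-[(3R)-5-(tert-butyldimethylsilyloxy)-3-methylpentyl]-2-methyl-2-(3-oxopentyl)-5-(prop-1-en-2-yl)cyclohexan-1-one | O=C1C[C@@H](C(C)=C)C[C@H](CC[C@@H](C)CCO[Si](C)(C)C(C)(C)C)[C@@]1(C)CCC(=O)CC | intermediate (not isolated)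
12 | ring-A ketol: 5-hydroxy-4-methyl-3-ketone of the decalin (C4 and C5 configuration immaterial; C7, C9, C10 as in 13) | CC1C2(O)C[C@@H](C(C)=C)C[C@H](CC[C@@H](C)CCO[Si](C)(C)C(C)(C)C)[C@@]2(C)CCC1=O | intermediate (not isolated)
13 | (4aR,5S,7S)-5-[(3R)-5-(tert-butyldimethylsilyloxy)-3-methylpentyl]-1,4a-dimethyl-7-(prop-1-en-2-yl)-4,4a,5,6,7,8-hexahydronaphthalen-2(3H)-one (key-step product; C3=O, C4=C5, 7α-isopropenyl, 9β-chain, 10β-CH3) | CC1=C2C[C@@H](C(C)=C)C[C@H](CC[C@@H](C)CCO[Si](C)(C)C(C)(C)C)[C@@]2(C)CCC1=O | intermediate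
14 | lithium C3=C4 enolate of the trans-fused 4-methyl-3-ketone (5α-H) | CC=1[C@@H]2C[C@@H](C(C)=C)C[C@H](CC[C@@H](C)CCO[Si](C)(C)C(C)(C)C)[C@@]2(C)CCC=1O[Li] | intermediate (not isolated)
15 | 15-(tert-butyldimethylsilyloxy)-7α-(prop-1-en-2-yl)-17-norlabdan-3-one | CC1(C)[C@@H]2C[C@@H](C(C)=C)C[C@H](CC[C@@H](C)CCO[Si](C)(C)C(C)(C)C)[C@@]2(C)CCC1=O | intermediate
16 | 7α-(2-hydroperoxy-2-methoxyethan-1,1-diyl... i.e. 1-hydroperoxy-1-methoxyethyl) derivative of the 3-ketone | CC1(C)[C@@H]2C[C@@H](C(C)(OC)OO)C[C@H](CC[C@@H](C)CCO[Si](C)(C)C(C)(C)C)[C@@]2(C)CCC1=O | intermediate (not isolated)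
17 | peracetate of 16 | CC1(C)[C@@H]2C[C@@H](C(C)(OC)OOC(C)=O)C[C@H](CC[C@@H](C)CCO[Si](C)(C)C(C)(C)C)[C@@]2(C)CCC1=O | intermediate (not isolated)
18 | 7α-acetoxy-15-(tert-butyldimethylsilyloxy)-17-norlabdan-3-one | CC1(C)[C@@H]2C[C@@H](OC(C)=O)C[C@H](CC[C@@H](C)CCO[Si](C)(C)C(C)(C)C)[C@@]2(C)CCC1=O | intermediate
19 | C3 hydrazone of 7α,15-dihydroxy-17-norlabdan-3-one (drawn after loss of acetate and silyl ether; the order of these events is immaterial) | CC1(C)[C@@H]2C[C@@H](O)C[C@H](CC[C@@H](C)CCO)[C@@]2(C)CCC1=NN | intermediate (not isolated)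
20 | 17-norlabdane-7α,15-diol | CC1(C)[C@@H]2C[C@@H](O)C[C@H](CC[C@@H](C)CCO)[C@@]2(C)CCC1 | intermediate
21 | 15-(tert-butyldimethylsilyloxy)-17-norlabdan-7α-ol | CC1(C)[C@@H]2C[C@@H](O)C[C@H](CC[C@@H](C)CCO[Si](C)(C)C(C)(C)C)[C@@]2(C)CCC1 | intermediate
22 | 15-(tert-butyldimethylsilyloxy)-17-norlabdan-7-one | CC1(C)[C@@H]2CC(=O)C[C@H](CC[C@@H](C)CCO[Si](C)(C)C(C)(C)C)[C@@]2(C)CCC1 | intermediate
23 | 15-(tert-butyldimethylsilyloxy)-8-(hydroxymethylene)-17-norlabdan-7-one (chelated enol of the 8-formyl ketone) | CC1(C)[C@@H]2CC(=O)C(=CO)[C@H](CC[C@@H](C)CCO[Si](C)(C)C(C)(C)C)[C@@]2(C)CCC1 | intermediate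
24 | 15-(tert-butyldimethylsilyloxy)labd-8(17)-en-7-one | CC1(C)[C@@H]2CC(=O)C(=C)[C@H](CC[C@@H](C)CCO[Si](C)(C)C(C)(C)C)[C@@]2(C)CCC1 | intermediate
25 | 15-(tert-butyldimethylsilyloxy)labd-8(17)-en-7β-ol | CC1(C)[C@@H]2C[C@H](O)C(=C)[C@H](CC[C@@H](C)CCO[Si](C)(C)C(C)(C)C)[C@@]2(C)CCC1 | intermediate
26 | 7α-acetoxy-15-(tert-butyldimethylsilyloxy)labd-8(17)-ene | CC1(C)[C@@H]2C[C@@H](OC(C)=O)C(=C)[C@H](CC[C@@H](C)CCO[Si](C)(C)C(C)(C)C)[C@@]2(C)CCC1 | intermediate
27 | 7α-acetoxylabd-8(17)-en-15-ol | CC1(C)[C@@H]2C[C@@H](OC(C)=O)C(=C)[C@H](CC[C@@H](C)CCO)[C@@]2(C)CCC1 | intermediate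
28 | (5S,7R,9R,10S,13R)-7α-acetoxylabd-8(17)-en-15-oic acid (CNP0156001.3) | C=C1[C@H](OC(C)=O)C[C@H]2C(C)(C)CCC[C@]2(C)[C@H]1CC[C@@H](C)CC(=O)O | target

**Totals**

Total steps: 17. Longest linear sequence: 17 steps (1 → 28); carvone 6 enters at step 5 and ethyl vinyl ketone 9 at step 6.

**Steps most likely to fail**

Step 6. The silyl group may be stripped from 8 by adventitious acid before the C–C bond forms, the vinyl ketone may oligomerise on the Lewis acid, or the faces of C10 may not be discriminated well enough. The fallback replaces cationic activation of the enone by an anionic Michael addition to a stabilised acceptor (the α-silyl vinyl ketone variant of the Robinson annulation). It sets out from 8, which MeLi in THF at 0 °C should convert into the regiodefined lithium enolate F1. At −78 °C this enolate should add to 2-(trimethylsilyl)pent-1-en-3-one, again anti to the C9 chain, to give the 2-silyl 1,5-diketone F2. NaOMe in MeOH should then remove the silicon, which returns the route to diketone 11, and the same base closes it to 13.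

Step 12. Formylation may leak to C6, or conversion may stall because the C8 methylene next to the branched C9 enolises slowly under equilibrating conditions. The fallback uses kinetic enolate aminomethylation and elimination instead of thermodynamic acylation. It sets out from 22, which LiN(i-Pr)2 in THF at −78 °C should deprotonate at C8 to give the lithium enolate F3; the axial C8 hydrogen faces one syn-axial methyl, the axial C6 hydrogen two. Trapping with H2C=NMe2+ I− should give the Mannich base F4, MeI its methiodide F5, and aqueous NaHCO3 in CH2Cl2 the elimination product 24, where the route is rejoined without passing through 23.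

Step 15. Acetate may attack the terminal C17 with allylic transposition, or the activated alcohol may eliminate to a diene, instead of direct displacement at C7. The fallback sets C7 by reagent-controlled reduction so that no substitution at C7 is needed. It sets out from enone 24: Corey–Bakshi–Shibata reduction with (S)-1-methyl-3,3-diphenyltetrahydro-1H,3H-pyrrolo[1,2-c][1,3,2]oxazaborole (cat.) and catecholborane in toluene at −78 °C should deliver hydride to the β face and give the 7α-alcohol F6. Acetylation with Ac2O, pyridine and 4-(dimethylamino)pyridine then returns the route at 26.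

**Further compounds**

F1 | step 6 | lithium enolate of the 9-alkylated dihydrocarvone (C5–OLi, C5=C10) | CC(=C)[C@H]1C[C@H](CC[C@@H](C)CCO[Si](C)(C)C(C)(C)C)C(C)=C(O[Li])C1
F2 | step 6 | 2-silyl 1,5-diketone: 11 carrying SiMe3 on C2 (C2 configuration immaterial) | O=C1C[C@@H](C(C)=C)C[C@H](CC[C@@H](C)CCO[Si](C)(C)C(C)(C)C)[C@@]1(C)CC([Si](C)(C)C)C(=O)CC
F3 | step 12 | kinetic lithium enolate of 22 (C7–OLi, C7=C8) | CC1(C)[C@@H]2CC(O[Li])=C[C@H](CC[C@@H](C)CCO[Si](C)(C)C(C)(C)C)[C@@]2(C)CCC1
F4 | step 12 | Mannich base: 8-(dimethylaminomethyl)-15-(tert-butyldimethylsilyloxy)-17-norlabdan-7-one (C8 configuration immaterial) | CC1(C)[C@@H]2CC(=O)C(CN(C)C)[C@H](CC[C@@H](C)CCO[Si](C)(C)C(C)(C)C)[C@@]2(C)CCC1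
F5 | step 12 | methiodide of F4 | CC1(C)[C@@H]2CC(=O)C(C[N+](C)(C)C)[C@H](CC[C@@H](C)CCO[Si](C)(C)C(C)(C)C)[C@@]2(C)CCC1.[I-]
F6 | step 15 | 15-(tert-butyldimethylsilyloxy)labd-8(17)-en-7α-ol | CC1(C)[C@@H]2C[C@@H](O)C(=C)[C@H](CC[C@@H](C)CCO[Si](C)(C)C(C)(C)C)[C@@]2(C)CCC1
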